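The C4–C4a bond of the pyran ring (ring C) is the disconnection on which everything rests. C4a is flanked by the O1-bearing C8a and the oxygenated C5 and stands para to the oxygenated C7, so it is the most nucleophilic carbon of ring A. C3, next to C4, bears oxygen, so an epoxide spanning C3–C4 attacked by ring A accounts for both features. In one operation the key step closes ring C by a 6-endo Friedel–Crafts opening and unveils the C3 hydroxyl, leaving both stereocentres alone. Its precursor is the threo (R,R) ether in which 3,5-bis(benzyloxy)phenol is bound to the benzylic carbon of an aryl oxiranyl carbinol, reached by Sharpless kinetic resolution and Mitsunobu inversion.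

Key step: step 4

Assumption: 3-(benzyloxy)-4-methoxybenzaldehyde and 3,4,5-tris(benzyloxy)benzoic acid are bought as such; erythro and threo refer to the Fischer projection of the C2–C3 chain, so the erythro epoxy alcohol is (S)-carbinol/(R)-oxirane and the threo ether is (R,R), which maps onto (2R,3R) in the chroman.

Step 1
Reactants: 1 3-(benzyloxy)-4-methoxybenzaldehyde; 2 vinylmagnesium bromide
Product: 3 rac-1-[3-(benzyloxy)-4-methoxyphenyl]prop-2-en-1-ol
Conditions: THF, −78 °C to 0 °C; then H2O
Reagents that add atoms: none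
Why: Grignard 1,2-addition to an aromatic aldehyde should give the secondary allylic alcohol; the carbinol stereocentre forms without control, which is intended because step 2 resolves it.

Step 2
Reactants: 3 rac-1-[3-(benzyloxy)-4-methoxyphenyl]prop-2-en-1-ol
Product: 4 (S)-[3-(benzyloxy)-4-methoxyphenyl][(2R)-oxiran-2-yl]methanol (erythro)
Conditions: Ti(OiPr)4 (0.1 equiv), L-(+)-diisopropyl tartrate (0.15 equiv), t-BuOOH (0.5 equiv), 4 Å MS, CH2Cl2, −20 °C
Reagents that add atoms: tert-butyl hydroperoxide, CC(C)(C)OO
Why: Sharpless kinetic resolution by asymmetric epoxidation: the titanium–L-(+)-tartrate catalyst should epoxidise the (R)-enantiomer of 3 much faster than the (S)-enantiomer and deliver oxygen to the vinyl face that gives the erythro product, so the catalyst fixes the carbinol as S and the new oxirane carbon as R, and the unreacted (S)-enantiomer of 3 is removed by chromatography.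

Step 3
Reactants: 4 (S)-[3-(benzyloxy)-4-methoxyphenyl][(2R)-oxiran-2-yl]methanol; 5 3,5-bis(benzyloxy)phenol
Product: 6 (2R)-2-{(R)-[3-(benzyloxy)-4-methoxyphenyl][3,5-bis(benzyloxy)phenoxy]methyl}oxirane (threo)
Conditions: PPh3, diisopropyl azodicarboxylate, toluene, 0 °C to rt
Reagents that add atoms: none
Why: Mitsunobu etherification: the alkoxyphosphonium ion of the carbinol should be displaced by the phenoxide of 5 in an SN2 step with inversion, turning the erythro (S)-carbinol into the threo (R) aryl ether, while the electron-withdrawing oxirane next to the carbinol disfavours ionisation and the oxirane carbon is not touched.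

Step 4
Reactants: 6 (2R)-2-{(R)-[3-(benzyloxy)-4-methoxyphenyl][3,5-bis(benzyloxy)phenoxy]methyl}oxirane
Product: 7 (2R,3R)-5,7-bis(benzyloxy)-2-[3-(benzyloxy)-4-methoxyphenyl]-3,4-dihydro-2H-chromen-3-ol
Conditions: AuCl3 (5 mol %), AgOSO2CF3 (15 mol %), ClCH2CH2Cl, 0 °C to rt
Reagents that add atoms: none
Why: The cationic trivalent gold species formed from AuCl3 and AgOSO2CF3 binds the oxirane oxygen, the ring A carbon ortho to the ether oxygen and para to a benzyloxy group attacks the unsubstituted oxirane carbon in an SN2-like intramolecular Friedel–Crafts alkylation, and loss of the arenium proton restores aromaticity and releases the C3 hydroxyl. The closest known reaction type is the Lewis-acid-catalysed epoxy–arene cyclisation of aryl ethers of 2,3-epoxy alcohols to chroman-3-ols. Ring C closes in the 6-endo-tet mode through the new C4–C4a bond; the 5-exo alternative would require attack at the internal oxirane carbon, which is more hindered and is deactivated inductively by the aryloxy-bearing C2. No stereocentre is formed, and since neither the C2–O nor the C3–O bond is broken the threo (R,R) ether should become the 2,3-cis (2R,3R) chromanol. The step needs opening at the primary carbon without heterolysis of the benzylic C2–O bond, which the two equivalent, doubly activated ortho positions of ring A, the oxirane next to C2 and the mild catalytic activation at low temperature should secure.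

Step 5
Reactants: 7 (2R,3R)-5,7-bis(benzyloxy)-2-[3-(benzyloxy)-4-methoxyphenyl]-3,4-dihydro-2H-chromen-3-ol; 8 3,4,5-tris(benzyloxy)benzoic acid
Product: 9 (2R,3R)-5,7-bis(benzyloxy)-2-[3-(benzyloxy)-4-methoxyphenyl]-3,4-dihydro-2H-chromen-3-yl 3,4,5-tris(benzyloxy)benzoate
Conditions: N,N'-dicyclohexylcarbodiimide, 4-(dimethylamino)pyridine (cat.), CH2Cl2, 0 °C to rt
Reagents that add atoms: none
Why: Steglich esterification: the carbodiimide activates acid 8 and the aminopyridine transfers the acyl group to the axial C3 hydroxyl, the only free hydroxyl of 7, without touching a stereocentre.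

Step 6
Reactants: 9 (2R,3R)-5,7-bis(benzyloxy)-2-[3-(benzyloxy)-4-methoxyphenyl]-3,4-dihydro-2H-chromen-3-yl 3,4,5-tris(benzyloxy)benzoate
Product: 10 4'-O-methylepicatechin-3-O-gallate
Conditions: H2 (1 atm), Pd(OH)2/C, THF/MeOH, rt
Reagents that add atoms: none
Why: Catalytic hydrogenolysis should cleave all six benzyl ethers under neutral conditions, under which the methyl ether, the gallate ester and the cyclic benzylic C2–O1 ether of a flavan-3-ol persist and no stereocentre is affected.

Compound list
1 | 3-(benzyloxy)-4-methoxybenzaldehyde | COc1ccc(C=O)cc1OCc1ccccc1 | starting material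
2 | vinylmagnesium bromide | C=C[Mg]Br | starting material
3 | rac-1-[3-(benzyloxy)-4-methoxyphenyl]prop-2-en-1-ol | COc1ccc(C(O)C=C)cc1OCc1ccccc1 | intermediate
4 | (S)-[3-(benzyloxy)-4-methoxyphenyl][(2R)-oxiran-2-yl]methanol (erythro) | COc1ccc([C@H](O)[C@H]2CO2)cc1OCc1ccccc1 | intermediate
5 | 3,5-bis(benzyloxy)phenol | Oc1cc(OCc2ccccc2)cc(OCc2ccccc2)c1 | starting material
6 | (2R)-2-{(R)-[3-(benzyloxy)-4-methoxyphenyl][3,5-bis(benzyloxy)phenoxy]methyl}oxirane (threo) | COc1ccc([C@@H](Oc2cc(OCc3ccccc3)cc(OCc3ccccc3)c2)[C@H]2CO2)cc1OCc1ccccc1 | intermediate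
7 | (2R,3R)-5,7-bis(benzyloxy)-2-[3-(benzyloxy)-4-methoxyphenyl]-3,4-dihydro-2H-chromen-3-ol | COc1ccc([C@H]2Oc3cc(OCc4ccccc4)cc(OCc4ccccc4)c3C[C@H]2O)cc1OCc1ccccc1 | intermediate
8 | 3,4,5-tris(benzyloxy)benzoic acid | OC(=O)c1cc(OCc2ccccc2)c(OCc2ccccc2)c(OCc2ccccc2)c1 | starting material
9 | (2R,3R)-5,7-bis(benzyloxy)-2-[3-(benzyloxy)-4-methoxyphenyl]-3,4-dihydro-2H-chromen-3-yl 3,4,5-tris(benzyloxy)benzoate | COc1ccc([C@H]2Oc3cc(OCc4ccccc4)cc(OCc4ccccc4)c3C[C@H]2OC(=O)c2cc(OCc3ccccc3)c(OCc3ccccc3)c(OCc3ccccc3)c2)cc1OCc1ccccc1 | intermediate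
10 | 4'-O-methylepicatechin-3-O-gallate, (2R,3R) | COc1ccc([C@H]2Oc3cc(O)cc(O)c3C[C@H]2OC(=O)c2cc(O)c(O)c(O)c2)cc1O | target

Total step count: 6. Longest linear sequence: 6 steps (1 → 3 → 4 → 6 → 7 → 9 → 10).

Steps most likely to fail

Most at risk is step 4. Under Lewis-acid activation the benzylic C2–O bond, which is para to the methoxy group, may break heterolytically, leading to epimerisation at C2 or loss of the phenol. The arene may also attack the internal oxirane carbon. The fallback makes the same C4–C4a bond by an anionic closure that needs no acid; it sets out from compounds 5 and 4 and comes back at compound 7. Phenol 5 would be iodinated ortho to the hydroxyl (N-iodosuccinimide, CH2Cl2, −20 °C) to give 3,5-bis(benzyloxy)-2-iodophenol F1. Mitsunobu coupling of that phenol with 4 (PPh3, diisopropyl azodicarboxylate, toluene, 0 °C) should give with inversion (2R)-2-{(R)-[3-(benzyloxy)-4-methoxyphenyl][3,5-bis(benzyloxy)-2-iodophenoxy]methyl}oxirane F2. Li2NiBr4 in THF at 0 °C should open the oxirane at its primary carbon to the bromohydrin (1R,2S)-1-[3-(benzyloxy)-4-methoxyphenyl]-1-[3,5-bis(benzyloxy)-2-iodophenoxy]-3-bromopropan-2-ol F3. Et3SiCl and imidazole in DMF should give its triethylsilyl ether F4. Iodine–lithium exchange (n-BuLi, THF, −78 °C, then warming to 0 °C) followed by Parham-type 6-exo-tet alkylation of the aryllithium by the primary bromide should give (2R,3R)-5,7-bis(benzyloxy)-2-[3-(benzyloxy)-4-methoxyphenyl]-3-(triethylsilyloxy)-3,4-dihydro-2H-chromene F5. Bu4NF in THF would then remove the silyl group to give 7.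

Second is step 3. The activated carbinol may ionise with help from the para-methoxy group, so that inversion is incomplete, or the very electron-rich phenol may be alkylated on carbon. Because C3 is already fixed, a C2 epimer would be a separable diastereomer, so the first fault costs material and not enantiopurity. The fallback lowers the donor power of ring B before the carbinol exists, by carrying the 3'-oxygen as an arenesulfonate in place of the benzyl ether, and restores the benzyl ether after ring closure. Since the tuning group must be in place before the carbinol is made, the branch cannot start at 4. It sets out from compound 2 and from the parent phenol of 1, uses compound 5, and comes back at compound 7. The parent phenol, isovanillin F6, would be tosylated (4-methylbenzenesulfonyl chloride, Et3N, CH2Cl2) to 5-formyl-2-methoxyphenyl 4-methylbenzenesulfonate F7. Addition of 2 as in step 1 should give rac-5-(1-hydroxyprop-2-en-1-yl)-2-methoxyphenyl 4-methylbenzenesulfonate F8. The kinetic resolution of step 2 should give 5-{(S)-hydroxy[(2R)-oxiran-2-yl]methyl}-2-methoxyphenyl 4-methylbenzenesulfonate F9. Mitsunobu coupling with 5 should give 5-{(R)-[3,5-bis(benzyloxy)phenoxy][(2R)-oxiran-2-yl]methyl}-2-methoxyphenyl 4-methylbenzenesulfonate F10. The cyclisation of step 4 should give 5-[(2R,3R)-5,7-bis(benzyloxy)-3-hydroxy-3,4-dihydro-2H-chromen-2-yl]-2-methoxyphenyl 4-methylbenzenesulfonate F11. KOH in MeOH/THF at 50 °C should cleave the sulfonate to (2R,3R)-5,7-bis(benzyloxy)-2-(3-hydroxy-4-methoxyphenyl)-3,4-dihydro-2H-chromen-3-ol F12. Benzyl bromide and K2CO3 in DMF should then benzylate the phenol only and give 7.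

Third is step 2. Epoxidation of a monosubstituted vinyl group is slow, so the rate difference between the enantiomers may be too small, or the acid-sensitive epoxy alcohol may degrade during the long reaction. The fallback separates the enantiomers first by enzymatic acylation and then epoxidises the single enantiomer under hydroxyl direction; it sets out from compound 3 and comes back at compound 4. Immobilised Candida antarctica lipase B and vinyl acetate in toluene should acetylate the enantiomer in which the aryl group is the large and the vinyl group the medium substituent, giving (R)-1-[3-(benzyloxy)-4-methoxyphenyl]prop-2-en-1-yl acetate F13, which is separated from the unreacted (S)-alcohol. K2CO3 in MeOH should give (R)-1-[3-(benzyloxy)-4-methoxyphenyl]prop-2-en-1-ol F14. Ti(OiPr)4, L-(+)-diisopropyl tartrate and t-BuOOH in CH2Cl2 at −20 °C, now a matched pair that can be run to full conversion, should then epoxidise it to 4.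

Further compounds
F1 | step 4 | 3,5-bis(benzyloxy)-2-iodophenol | Oc1cc(OCc2ccccc2)cc(OCc2ccccc2)c1I
F2 | step 4 | (2R)-2-{(R)-[3-(benzyloxy)-4-methoxyphenyl][3,5-bis(benzyloxy)-2-iodophenoxy]methyl}oxirane | COc1ccc([C@@H](Oc2cc(OCc3ccccc3)cc(OCc3ccccc3)c2I)[C@H]2CO2)cc1OCc1ccccc1
F3 | step 4 | (1R,2S)-1-[3-(benzyloxy)-4-methoxyphenyl]-1-[3,5-bis(benzyloxy)-2-iodophenoxy]-3-bromopropan-2-ol | COc1ccc([C@@H](Oc2cc(OCc3ccccc3)cc(OCc3ccccc3)c2I)[C@H](O)CBr)cc1OCc1ccccc1
F4 | step 4 | triethylsilyl ether of F3 | COc1ccc([C@@H](Oc2cc(OCc3ccccc3)cc(OCc3ccccc3)c2I)[C@H](O[Si](CC)(CC)CC)CBr)cc1OCc1ccccc1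
F5 | step 4 | (2R,3R)-5,7-bis(benzyloxy)-2-[3-(benzyloxy)-4-methoxyphenyl]-3-(triethylsilyloxy)-3,4-dihydro-2H-chromene | COc1ccc([C@H]2Oc3cc(OCc4ccccc4)cc(OCc4ccccc4)c3C[C@H]2O[Si](CC)(CC)CC)cc1OCc1ccccc1
F6 | step 3 | isovanillin | COc1ccc(C=O)cc1O
F7 | step 3 | 5-formyl-2-methoxyphenyl 4-methylbenzenesulfonate | COc1ccc(C=O)cc1OS(=O)(=O)c1ccc(C)cc1
F8 | step 3 | rac-5-(1-hydroxyprop-2-en-1-yl)-2-methoxyphenyl 4-methylbenzenesulfonate | COc1ccc(C(O)C=C)cc1OS(=O)(=O)c1ccc(C)cc1
F9 | step 3 | 5-{(S)-hydroxy[(2R)-oxiran-2-yl]methyl}-2-methoxyphenyl 4-methylbenzenesulfonate | COc1ccc([C@H](O)[C@H]2CO2)cc1OS(=O)(=O)c1ccc(C)cc1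
F10 | step 3 | 5-{(R)-[3,5-bis(benzyloxy)phenoxy][(2R)-oxiran-2-yl]methyl}-2-methoxyphenyl 4-methylbenzenesulfonate | COc1ccc([C@@H](Oc2cc(OCc3ccccc3)cc(OCc3ccccc3)c2)[C@H]2CO2)cc1OS(=O)(=O)c1ccc(C)cc1
F11 | step 3 | 5-[(2R,3R)-5,7-bis(benzyloxy)-3-hydroxy-3,4-dihydro-2H-chromen-2-yl]-2-methoxyphenyl 4-methylbenzenesulfonate | COc1ccc([C@H]2Oc3cc(OCc4ccccc4)cc(OCc4ccccc4)c3C[C@H]2O)cc1OS(=O)(=O)c1ccc(C)cc1
F12 | step 3 | (2R,3R)-5,7-bis(benzyloxy)-2-(3-hydroxy-4-methoxyphenyl)-3,4-dihydro-2H-chromen-3-ol | COc1ccc([C@H]2Oc3cc(OCc4ccccc4)cc(OCc4ccccc4)c3C[C@H]2O)cc1O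
F13 | step 2 | (R)-1-[3-(benzyloxy)-4-methoxyphenyl]prop-2-en-1-yl acetate | COc1ccc([C@H](OC(C)=O)C=C)cc1OCc1ccccc1
F14 | step 2 | (R)-1-[3-(benzyloxy)-4-methoxyphenyl]prop-2-en-1-ol | COc1ccc([C@H](O)C=C)cc1OCc1ccccc1
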